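**Plan**

- Numbering: AcO–C1H=C2H–C3(OAc)(C20HO)–C4H2–C5H2–C6H=C7(CH3)–C8H2–C9H2–C10H, with C10–C15 the trimethylcyclohexene (ring A).
- Retrosynthesis: the acetates and the C1/C20 aldehyde levels go back to a C1,C3,C20-triol; then C7–C8 and C7–CH3 are cut in one operation; inside the fragments C2–C3 (aldol), C3–C4 (Grignard/oxalate) and C9–C10 (Claisen) are cut.
- Enabling feature: the C3 oxygen and C7 are bridged by C4–C5–C6, so O–C3–C4–C5–C6=C7 can be closed as a temporary 3,4-dihydro-2H-pyran (ring P). Ring P holds the oxygen cis to C5, which a stereospecific metallate shift at C7 turns into the (6E)-alkene.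
- Forward: ring A is bought with the enone. Fragment A (C8–C15 iodide) takes four steps and fragment B (ring P with C1–C7 and C20) seven. Ring P is the only ring made (step 11) and is opened in step 12, where the chain is joined (C7–C8, then C7–CH3); seven functional-group steps finish.
- Stereochemistry: C10 from a CBS reduction relayed by a suprafacial Johnson–Claisen shift; C3 from a Mukaiyama aldol catalysed by Cu(OTf)2 and a bis(oxazoline); (6E) from inversion at C7 in the migration and retention in the methylation; (1E) from the steric bias of quaternary C3 in the enol acetylation.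

Key step: step 12

Remark: the known facial preferences of the CBS reduction (larger ketone arm = the α-methylated alkene carbon) and of the Cu(OTf)2/bis(oxazoline) aldol of chelating α-keto esters are assumed to hold for the two substrates used here.

**Fragment A (C8–C15)**

Step 1
Reactants: 1 2,4,4-trimethylcyclohex-2-en-1-one
Product: 2 (1R)-2,4,4-trimethylcyclohex-2-en-1-ol
Conditions: (S)-1-methyl-3,3-diphenyltetrahydro-1H,3H-pyrrolo[1,2-c][1,3,2]oxazaborole [(S)-Me-CBS, 0.1 equiv], BH3·SMe2 (0.6 equiv), THF, −20 °C; MeOH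
Reagents that add atoms: none
Why: Corey–Bakshi–Shibata reduction, in which the ketone binds the oxazaborolidine anti to its larger arm (here the α-methylated alkene carbon), so the (S)-catalyst should deliver hydride to the face that gives the (1R)-alcohol, with 1,2-reduction favoured over conjugate reduction.

Step 2
Reactants: 2 (1R)-2,4,4-trimethylcyclohex-2-en-1-ol, 3 triethyl orthoacetate
Product: 5 ethyl 2-[(1S)-2,6,6-trimethylcyclohex-2-en-1-yl]acetate, via ketene acetal 4 (not isolated)
Conditions: MeC(OEt)3 (6 equiv), EtCO2H (0.1 equiv), 140 °C, EtOH distilled off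
Reagents that add atoms: triethyl orthoacetate 3, CCOC(C)(OCC)OCC
Why: Johnson–Claisen rearrangement, in which the [3,3]-shift of ketene acetal 4 forms the new C–C bond on the ring face the C–O bond leaves, so the (1R)-carbinol configuration should be relayed to the (1S)-ring carbon (C10 of the target) while the double bond moves to its final position.

Step 3
Reactants: 5 ethyl 2-[(1S)-2,6,6-trimethylcyclohex-2-en-1-yl]acetate
Product: 6 2-[(1S)-2,6,6-trimethylcyclohex-2-en-1-yl]ethan-1-ol
Conditions: LiAlH4, Et2O, 0 °C; aqueous work-up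
Reagents that add atoms: none
Why: Ester reduction with LiAlH4, which touches neither the trisubstituted alkene nor the stereocentre.

Step 4
Reactants: 6 2-[(1S)-2,6,6-trimethylcyclohex-2-en-1-yl]ethan-1-ol
Product: 7 1-iodo-2-[(1S)-2,6,6-trimethylcyclohex-2-en-1-yl]ethane
Conditions: I2, PPh3, imidazole, CH2Cl2, 0 °C → rt
Reagents that add atoms: iodine, II
Why: Appel-type iodination of an unhindered primary alcohol by SN2 displacement of the oxyphosphonium group, two carbons away from the stereocentre.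

**Fragment B (ring P, C1–C7 and C20)**

Step 5
Reactants: 8 S-tert-butyl thioacetate
Product: 9 1-(tert-butylsulfanyl)-1-(trimethylsilyloxy)ethene
Conditions: LiN(iPr)2 (1.05 equiv, commercial solution), THF, −78 °C; Me3SiCl; distillation
Reagents that add atoms: chlorotrimethylsilane, C[Si](C)(C)Cl
Why: Kinetic deprotonation of the thioester and O-silylation of its lithium enolate give the silyl ketene thioacetal needed as the nucleophile of step 7.

Step 6
Reactants: 10 (4-bromobut-1-yn-1-yl)trimethylsilane, 11 dimethyl oxalate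
Product: 13 methyl 2-oxo-6-(trimethylsilyl)hex-5-ynoate, via Grignard reagent 12 (not isolated)
Conditions: Mg, THF, 25–40 °C; then added to (CO2Me)2 (3 equiv), THF, −78 °C; 1 M HCl at −78 °C
Reagents that add atoms: dimethyl oxalate 11, COC(=O)C(=O)OC
Why: Grignard mono-addition to an oxalate diester, stopped at the α-keto ester because the tetrahedral magnesium alkoxide persists at −78 °C until the quench, with the silyl cap keeping the alkyne C–H away from the Grignard reagent.

Step 7
Reactants: 13 methyl 2-oxo-6-(trimethylsilyl)hex-5-ynoate, 9 1-(tert-butylsulfanyl)-1-(trimethylsilyloxy)ethene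
Product: 15 methyl (2R)-2-[2-(tert-butylsulfanyl)-2-oxoethyl]-2-hydroxy-6-(trimethylsilyl)hex-5-ynoate, via silyl ether 14 (not isolated)
Conditions: Cu(OTf)2 (0.10 equiv), 2,2′-(propane-2,2-diyl)bis[(4R)-4-tert-butyl-4,5-dihydro-1,3-oxazole] (0.11 equiv), THF, −78 °C; then 1 M HCl, THF, rt
Reagents that add atoms: 1-(tert-butylsulfanyl)-1-(trimethylsilyloxy)ethene 9, C=C(O[Si](C)(C)C)SC(C)(C)C
Why: Mukaiyama aldol addition catalysed by a C2-symmetric bis(oxazoline) complex of divalent copper, in which the keto ester chelates copper through both carbonyl oxygens, the tert-butyl groups of the (R,R)-ligand shield the si face of the ketone, and re-face attack should give the (R)-tertiary carbinol (C3 of the target).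

Step 8
Reactants: 15 methyl (2R)-2-[2-(tert-butylsulfanyl)-2-oxoethyl]-2-hydroxy-6-(trimethylsilyl)hex-5-ynoate
Product: 16 (2R)-2-[4-(trimethylsilyl)but-3-yn-1-yl]butane-1,2,4-triol
Conditions: 15 added to LiAlH4 (3 equiv), THF, 0 °C → rt; aqueous work-up
Reagents that add atoms: none
Why: LiAlH4 reduces both the methyl ester and the thioester to primary alcohols, while inverse addition keeps the aldolate short-lived against retro-aldol cleavage and the silylalkyne is inert.

Step 9
Reactants: 16 (2R)-2-[4-(trimethylsilyl)but-3-yn-1-yl]butane-1,2,4-triol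
Product: 17 (3R)-1-(triisopropylsilyloxy)-3-[(triisopropylsilyloxy)methyl]-7-(trimethylsilyl)hept-6-yn-3-ol
Conditions: iPr3SiCl (2.4 equiv), imidazole (5 equiv), 4-(dimethylamino)pyridine (0.1 equiv), DMF, rt
Reagents that add atoms: chlorotriisopropylsilane, CC(C)[Si](Cl)(C(C)C)C(C)C
Why: Silylation with a bulky chlorosilane discriminates sterically, so the two primary hydroxyls react and the tertiary hydroxyl needed as the ring oxygen stays free.

Step 10
Reactants: 17 (3R)-1-(triisopropylsilyloxy)-3-[(triisopropylsilyloxy)methyl]-7-(trimethylsilyl)hept-6-yn-3-ol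
Product: 18 (3R)-1-(triisopropylsilyloxy)-3-[(triisopropylsilyloxy)methyl]hept-6-yn-3-ol
Conditions: K2CO3 (0.3 equiv), MeOH, rt
Reagents that add atoms: none
Why: Base-catalysed methanolysis of the C(sp)–Si bond frees the terminal alkyne and leaves the hindered triisopropylsilyl ethers intact.

Step 11
Reactants: 18 (3R)-1-(triisopropylsilyloxy)-3-[(triisopropylsilyloxy)methyl]hept-6-yn-3-ol
Product: 19 (2R)-2-[2-(triisopropylsilyloxy)ethyl]-2-[(triisopropylsilyloxy)methyl]-3,4-dihydro-2H-pyran
Conditions: W(CO)6 (0.25 equiv), 1,4-diazabicyclo[2.2.2]octane (2 equiv), THF, hν (350 nm), 60 °C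
Reagents that add atoms: none
Why: Tungsten-catalysed alkynol cycloisomerisation, in which a photogenerated W(CO)5 fragment converts the terminal alkyne into a vinylidene, the tertiary hydroxyl adds to its metal-bound carbon (6-endo overall) and protodemetalation releases ring P without touching the quaternary centre.

**Coupling**

Step 12
Reactants: 19 (2R)-2-[2-(triisopropylsilyloxy)ethyl]-2-[(triisopropylsilyloxy)methyl]-3,4-dihydro-2H-pyran, 7 1-iodo-2-[(1S)-2,6,6-trimethylcyclohex-2-en-1-yl]ethane, 20 iodomethane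
Product: 25 (3R,6E)-7-methyl-1-(triisopropylsilyloxy)-3-[(triisopropylsilyloxy)methyl]-9-[(1S)-2,6,6-trimethylcyclohex-2-en-1-yl]non-6-en-3-ol, via alkyllithium 21 (not isolated), via lithiated pyran 22 (not isolated), via mixed cuprate 23 (not isolated), via alkenylcopper 24 (not isolated)
Conditions: (a) 7, t-BuLi (2.1 equiv), pentane/Et2O 3:2, −78 °C → rt; (b) 19, t-BuLi (1.2 equiv), THF, −78 → 0 °C; (c) solution (a), CuBr·SMe2 (1.0 equiv), Et2O/Me2S, −78 °C, then solution (b), −78 → 0 °C → rt; (d) MeI (5 equiv), 0 °C → rt; aq NH4Cl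
Reagents that add atoms: iodomethane 20, CI
Why: tert-Butyllithium exchanges the iodide of 7 and, in a second flask, removes the vinylic C7–H next to oxygen in 19; the two organolithiums are united on CuBr·SMe2 as the mixed alkyl(alkenyl)cuprate 23 of monovalent copper. In 23 the alkyl ligand moves from copper to C7 while the C7–O bond breaks (1,2-metallate rearrangement); the shift goes with inversion at the sp2 carbon, so copper takes the site the ring oxygen held, cis to C5, and C8 ends up trans to C5 in 24. Iodomethane then replaces copper with retention, which puts the methyl group cis to C5 and gives the (6E)-alkene. The closest known reaction type is the copper-mediated 1,2-metallate rearrangement of α-lithiated 2,3-dihydrofurans and 3,4-dihydro-2H-pyrans with alkylation of the resulting alkenylcopper, extended here only in that the leaving oxygen is a tertiary alkoxide. No ring is closed (ring P is opened and its oxygen becomes the C3 hydroxyl) and no stereocentre is formed; C3 and C10 arrive enantiopure and no bond to either is broken. The selectivity needed is geometric, and it is secured by the ring, which holds oxygen cis to C5 before the shift, and by the 1:1:1 stoichiometry, which leaves the C8 alkyl group as the only ligand able to migrate.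

**End-game**

Step 13
Reactants: 25 (3R,6E)-7-methyl-1-(triisopropylsilyloxy)-3-[(triisopropylsilyloxy)methyl]-9-[(1S)-2,6,6-trimethylcyclohex-2-en-1-yl]non-6-en-3-ol
Product: 26 (3R,6E)-3-(hydroxymethyl)-7-methyl-9-[(1S)-2,6,6-trimethylcyclohex-2-en-1-yl]non-6-ene-1,3-diol
Conditions: Bu4NF (3 equiv), THF, rt; H2O
Reagents that add atoms: none
Why: Fluoride-induced desilylation cleaves both Si–O bonds and leaves the alkenes and stereocentres alone.

Step 14
Reactants: 26 (3R,6E)-3-(hydroxymethyl)-7-methyl-9-[(1S)-2,6,6-trimethylcyclohex-2-en-1-yl]non-6-ene-1,3-diol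
Product: 27 2-[(4R)-2,2-dimethyl-4-{(3E)-4-methyl-6-[(1S)-2,6,6-trimethylcyclohex-2-en-1-yl]hex-3-en-1-yl}-1,3-dioxolan-4-yl]ethan-1-ol
Conditions: Me2C(OMe)2 (1.2 equiv), pyridinium p-toluenesulfonate (0.05 equiv), acetone, rt
Reagents that add atoms: 2,2-dimethoxypropane, COC(C)(C)OC
Why: Acetonide formation under thermodynamic control should favour the five-membered dioxolane across the C20/C3 1,2-diol over the 1,3-dioxane, which would carry a 1,3-diaxial contact between an acetal methyl and a substituent of quaternary C3, so the C1 hydroxyl stays free.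

Step 15
Reactants: 27 2-[(4R)-2,2-dimethyl-4-{(3E)-4-methyl-6-[(1S)-2,6,6-trimethylcyclohex-2-en-1-yl]hex-3-en-1-yl}-1,3-dioxolan-4-yl]ethan-1-ol
Product: 28 2-[(4R)-2,2-dimethyl-4-{(3E)-4-methyl-6-[(1S)-2,6,6-trimethylcyclohex-2-en-1-yl]hex-3-en-1-yl}-1,3-dioxolan-4-yl]acetaldehyde
Conditions: Dess–Martin periodinane (1.2 equiv), pyridine (3 equiv), CH2Cl2, 0 °C → rt
Reagents that add atoms: none
Why: Dess–Martin oxidation of the primary alcohol under buffered, non-enolising conditions, so the β-oxygen at C3 is not eliminated.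

Step 16
Reactants: 28 2-[(4R)-2,2-dimethyl-4-{(3E)-4-methyl-6-[(1S)-2,6,6-trimethylcyclohex-2-en-1-yl]hex-3-en-1-yl}-1,3-dioxolan-4-yl]acetaldehyde
Product: 29 (E)-2-[(4R)-2,2-dimethyl-4-{(3E)-4-methyl-6-[(1S)-2,6,6-trimethylcyclohex-2-en-1-yl]hex-3-en-1-yl}-1,3-dioxolan-4-yl]ethenyl acetate
Conditions: Ac2O (5 equiv), Et3N (5 equiv), 4-(dimethylamino)pyridine (0.2 equiv), THF, 25 → 60 °C
Reagents that add atoms: acetic anhydride, CC(=O)OC(C)=O
Why: Enol acetylation by reversible amine-mediated enolisation and O-acylation by the acetylpyridinium ion, in which the quaternary C3 neighbour should disfavour the (Z)-enol ester and the ketal oxygen at C3 is a poor leaving group for E1cB loss.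

Step 17
Reactants: 29 (E)-2-[(4R)-2,2-dimethyl-4-{(3E)-4-methyl-6-[(1S)-2,6,6-trimethylcyclohex-2-en-1-yl]hex-3-en-1-yl}-1,3-dioxolan-4-yl]ethenyl acetate
Product: 30 (1E,3R,6E)-3-hydroxy-3-(hydroxymethyl)-7-methyl-9-[(1S)-2,6,6-trimethylcyclohex-2-en-1-yl]nona-1,6-dien-1-yl acetate
Conditions: AcOH/H2O (4:1), 40 °C
Reagents that add atoms: none
Why: Acid-catalysed ketal hydrolysis through the 2-propyl oxocarbenium ion, which should be much faster in dilute acetic acid than hydrolysis of the enol acetate or ionisation of the tertiary allylic C–O bond.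

Step 18
Reactants: 30 (1E,3R,6E)-3-hydroxy-3-(hydroxymethyl)-7-methyl-9-[(1S)-2,6,6-trimethylcyclohex-2-en-1-yl]nona-1,6-dien-1-yl acetate
Product: 31 (1E,3R,6E)-3-formyl-3-hydroxy-7-methyl-9-[(1S)-2,6,6-trimethylcyclohex-2-en-1-yl]nona-1,6-dien-1-yl acetate
Conditions: SO3·pyridine (3 equiv), DMSO, iPr2NEt (5 equiv), CH2Cl2, 0 °C; aq NaHCO3
Reagents that add atoms: none
Why: Parikh–Doering oxidation (activated DMSO) takes the primary alcohol to the aldehyde without cleaving the 1,2-diol, and C3 carries no hydrogen, so the new aldehyde cannot epimerise.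

Step 19
Reactants: 31 (1E,3R,6E)-3-formyl-3-hydroxy-7-methyl-9-[(1S)-2,6,6-trimethylcyclohex-2-en-1-yl]nona-1,6-dien-1-yl acetate
Product: 32 (1E,3R,6E)-3-(acetyloxy)-3-formyl-7-methyl-9-[(1S)-2,6,6-trimethylcyclohex-2-en-1-yl]nona-1,6-dien-1-yl acetate
Conditions: Ac2O (10 equiv), Et3N, 4-(dimethylamino)pyridine (1 equiv), CH2Cl2, rt
Reagents that add atoms: acetic anhydride, CC(=O)OC(C)=O
Why: Nucleophile-catalysed acetylation of the tertiary hydroxyl, which breaks no bond at C3 and meets an aldehyde that has no α-hydrogen to enolise.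

**Compound list**

1 | 2,4,4-trimethylcyclohex-2-en-1-one | CC1=CC(C)(C)CCC1=O | starting material
2 | (1R)-2,4,4-trimethylcyclohex-2-en-1-ol | O[C@@H]1CCC(C)(C)C=C1C | intermediate
3 | triethyl orthoacetate | CCOC(C)(OCC)OCC | starting material
4 | 1-ethoxy-1-{[(1R)-2,4,4-trimethylcyclohex-2-en-1-yl]oxy}ethene | C=C(OCC)O[C@@H]1CCC(C)(C)C=C1C | intermediate (not isolated)
5 | ethyl 2-[(1S)-2,6,6-trimethylcyclohex-2-en-1-yl]acetate | CCOC(=O)C[C@@H]1C(C)=CCCC1(C)C | intermediate
6 | 2-[(1S)-2,6,6-trimethylcyclohex-2-en-1-yl]ethan-1-ol | OCC[C@@H]1C(C)=CCCC1(C)C | intermediate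
7 | 1-iodo-2-[(1S)-2,6,6-trimethylcyclohex-2-en-1-yl]ethane | ICC[C@@H]1C(C)=CCCC1(C)C | intermediate
8 | S-tert-butyl thioacetate | CC(=O)SC(C)(C)C | starting material
9 | 1-(tert-butylsulfanyl)-1-(trimethylsilyloxy)ethene | C=C(O[Si](C)(C)C)SC(C)(C)C | intermediate
10 | (4-bromobut-1-yn-1-yl)trimethylsilane | C[Si](C)(C)C#CCCBr | starting material
11 | dimethyl oxalate | COC(=O)C(=O)OC | starting material
12 | [4-(trimethylsilyl)but-3-yn-1-yl]magnesium bromide | C[Si](C)(C)C#CCC[Mg]Br | intermediate (not isolated)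
13 | methyl 2-oxo-6-(trimethylsilyl)hex-5-ynoate | COC(=O)C(=O)CCC#C[Si](C)(C)C | intermediate
14 | methyl (2R)-2-[2-(tert-butylsulfanyl)-2-oxoethyl]-6-(trimethylsilyl)-2-(trimethylsilyloxy)hex-5-ynoate | CC(C)(C)SC(=O)C[C@@](O[Si](C)(C)C)(C(=O)OC)CCC#C[Si](C)(C)C | intermediate (not isolated)
15 | methyl (2R)-2-[2-(tert-butylsulfanyl)-2-oxoethyl]-2-hydroxy-6-(trimethylsilyl)hex-5-ynoate | CC(C)(C)SC(=O)C[C@@](O)(C(=O)OC)CCC#C[Si](C)(C)C | intermediate
16 | (2R)-2-[4-(trimethylsilyl)but-3-yn-1-yl]butane-1,2,4-triol | OCC[C@@](CO)(CCC#C[Si](C)(C)C)O | intermediate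
17 | (3R)-1-(triisopropylsilyloxy)-3-[(triisopropylsilyloxy)methyl]-7-(trimethylsilyl)hept-6-yn-3-ol | CC(C)[Si](C(C)C)(C(C)C)OCC[C@@](CO[Si](C(C)C)(C(C)C)C(C)C)(CCC#C[Si](C)(C)C)O | intermediate
18 | (3R)-1-(triisopropylsilyloxy)-3-[(triisopropylsilyloxy)methyl]hept-6-yn-3-ol | CC(C)[Si](C(C)C)(C(C)C)OCC[C@@](CO[Si](C(C)C)(C(C)C)C(C)C)(CCC#C)O | intermediate
19 | (2R)-2-[2-(triisopropylsilyloxy)ethyl]-2-[(triisopropylsilyloxy)methyl]-3,4-dihydro-2H-pyran | CC(C)[Si](C(C)C)(C(C)C)OCC[C@@]1(CO[Si](C(C)C)(C(C)C)C(C)C)CCC=CO1 | intermediate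
20 | iodomethane | CI | starting material
21 | {2-[(1S)-2,6,6-trimethylcyclohex-2-en-1-yl]ethyl}lithium | [Li]CC[C@@H]1C(C)=CCCC1(C)C | intermediate (not isolated)
22 | (2R)-6-lithio-2-[2-(triisopropylsilyloxy)ethyl]-2-[(triisopropylsilyloxy)methyl]-3,4-dihydro-2H-pyran | CC(C)[Si](C(C)C)(C(C)C)OCC[C@@]1(CO[Si](C(C)C)(C(C)C)C(C)C)CCC=C([Li])O1 | intermediate (not isolated)
23 | lithium {2-[(1S)-2,6,6-trimethylcyclohex-2-en-1-yl]ethyl}{(6R)-6-[2-(triisopropylsilyloxy)ethyl]-6-[(triisopropylsilyloxy)methyl]-5,6-dihydro-4H-pyran-2-yl}cuprate | [Li+].CC(C)[Si](C(C)C)(C(C)C)OCC[C@@]1(CO[Si](C(C)C)(C(C)C)C(C)C)CCC=C(O1)[Cu-]CC[C@@H]2C(C)=CCCC2(C)C | intermediate (not isolated)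
24 | lithium (3R,6Z)-7-cuprio-1-(triisopropylsilyloxy)-3-[(triisopropylsilyloxy)methyl]-9-[(1S)-2,6,6-trimethylcyclohex-2-en-1-yl]non-6-en-3-olate | CC(C)[Si](C(C)C)(C(C)C)OCC[C@@](CO[Si](C(C)C)(C(C)C)C(C)C)(CC/C=C(\[Cu])CC[C@@H]1C(C)=CCCC1(C)C)O[Li] | intermediate (not isolated)
25 | (3R,6E)-7-methyl-1-(triisopropylsilyloxy)-3-[(triisopropylsilyloxy)methyl]-9-[(1S)-2,6,6-trimethylcyclohex-2-en-1-yl]non-6-en-3-ol | CC(C)[Si](C(C)C)(C(C)C)OCC[C@@](CO[Si](C(C)C)(C(C)C)C(C)C)(CC/C=C(\C)CC[C@@H]1C(C)=CCCC1(C)C)O | intermediate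
26 | (3R,6E)-3-(hydroxymethyl)-7-methyl-9-[(1S)-2,6,6-trimethylcyclohex-2-en-1-yl]non-6-ene-1,3-diol | OCC[C@@](CO)(CC/C=C(\C)CC[C@@H]1C(C)=CCCC1(C)C)O | intermediate
27 | 2-[(4R)-2,2-dimethyl-4-{(3E)-4-methyl-6-[(1S)-2,6,6-trimethylcyclohex-2-en-1-yl]hex-3-en-1-yl}-1,3-dioxolan-4-yl]ethan-1-ol | CC1(C)OC[C@](CCO)(CC/C=C(\C)CC[C@@H]2C(C)=CCCC2(C)C)O1 | intermediate
28 | 2-[(4R)-2,2-dimethyl-4-{(3E)-4-methyl-6-[(1S)-2,6,6-trimethylcyclohex-2-en-1-yl]hex-3-en-1-yl}-1,3-dioxolan-4-yl]acetaldehyde | CC1(C)OC[C@](CC=O)(CC/C=C(\C)CC[C@@H]2C(C)=CCCC2(C)C)O1 | intermediate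
29 | (E)-2-[(4R)-2,2-dimethyl-4-{(3E)-4-methyl-6-[(1S)-2,6,6-trimethylcyclohex-2-en-1-yl]hex-3-en-1-yl}-1,3-dioxolan-4-yl]ethenyl acetate | CC1(C)OC[C@](/C=C/OC(C)=O)(CC/C=C(\C)CC[C@@H]2C(C)=CCCC2(C)C)O1 | intermediate
30 | (1E,3R,6E)-3-hydroxy-3-(hydroxymethyl)-7-methyl-9-[(1S)-2,6,6-trimethylcyclohex-2-en-1-yl]nona-1,6-dien-1-yl acetate | CC(=O)O/C=C/[C@@](CO)(CC/C=C(\C)CC[C@@H]1C(C)=CCCC1(C)C)O | intermediate
31 | (1E,3R,6E)-3-formyl-3-hydroxy-7-methyl-9-[(1S)-2,6,6-trimethylcyclohex-2-en-1-yl]nona-1,6-dien-1-yl acetate | CC(=O)O/C=C/[C@@](C=O)(CC/C=C(\C)CC[C@@H]1C(C)=CCCC1(C)C)O | intermediate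
32 | (1E,3R,6E)-3-(acetyloxy)-3-formyl-7-methyl-9-[(1S)-2,6,6-trimethylcyclohex-2-en-1-yl]nona-1,6-dien-1-yl acetate | CC(=O)O/C=C/[C@@](C=O)(CC/C=C(\C)CC[C@@H]1C(C)=CCCC1(C)C)OC(C)=O | target

**Count**

Total: 19 steps. Longest linear sequence: 14 steps (steps 6–19, from 10 and 11); fragment A (steps 1–4) and reagent 9 (step 5) are side branches.

**Steps most likely to fail**

1. Step 12. The mixed cuprate may scramble its ligands or decay before the 1,2-shift, and the hindered alkenylcopper may be captured by iodomethane only in part, which would leave a C7–H alkene. The fallback separates the two bond formations. Lithiated pyran 22, made from 19 as in step 12, would be alkylated directly with iodide 7 (THF/DMPU, −78 → 0 °C) to give the 6-alkyl dihydropyran (2R)-2-[2-(triisopropylsilyloxy)ethyl]-2-[(triisopropylsilyloxy)methyl]-6-{2-[(1S)-2,6,6-trimethylcyclohex-2-en-1-yl]ethyl}-3,4-dihydro-2H-pyran F1. The enol ether C7–O bond of this compound would then be replaced by C7–CH3 in a nickel-catalysed ring-opening cross-coupling with MeMgBr (NiCl2(PPh3)2, toluene, reflux). Zerovalent nickel formed in the flask inserts into the C7–O bond and methyl should take the place of oxygen with retention, cis to C5. This path sets out from 19 and 7 and comes back at 25; the same two bonds are formed and the same ring is opened.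

2. Step 16. Under amine-mediated enolisation the C3 ketal oxygen may be expelled from the enolate (E1cB) to give an enal, and kinetic O-acylation may erode the (1E) geometry. The fallback gives up enolate chemistry for acid-catalysed enol-ester exchange. Aldehyde 28 would be heated with isopropenyl acetate and a catalytic amount of p-toluenesulfonic acid while acetone distils. The neutral enol is acetylated under thermodynamic control, which should favour the (1E)-isomer, and in the anhydrous, acetone-rich medium the acetonide can only exchange with itself. This path sets out from 28 and comes back at 29; no new compound arises on it (F0).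

3. Step 19. Acylation of the congested tertiary hydroxyl may be slow enough for the α-hydroxy aldehyde to undergo a base-induced α-ketol shift or to oligomerise. The fallback installs the tertiary acetate before the aldehyde exists. Diol 30 would be converted with trimethyl orthoacetate and catalytic pyridinium p-toluenesulfonate (CH2Cl2, rt) into the cyclic orthoacetate (E)-2-[(4R)-2-methoxy-2-methyl-4-{(3E)-4-methyl-6-[(1S)-2,6,6-trimethylcyclohex-2-en-1-yl]hex-3-en-1-yl}-1,3-dioxolan-4-yl]ethenyl acetate F2 (both epimers at the orthoester carbon). Brief treatment with aqueous acetic acid should open the derived dioxolanylium ion to the ester of the more hindered oxygen, the tertiary acetate (1E,3R,6E)-3-(acetyloxy)-3-(hydroxymethyl)-7-methyl-9-[(1S)-2,6,6-trimethylcyclohex-2-en-1-yl]nona-1,6-dien-1-yl acetate F3. This is oxidised at once with Dess–Martin periodinane, before the acetyl group can shift to the primary oxygen. This path sets out from 30 and comes back at 32.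

**Further compounds**

F1 | step 12 | (2R)-2-[2-(triisopropylsilyloxy)ethyl]-2-[(triisopropylsilyloxy)methyl]-6-{2-[(1S)-2,6,6-trimethylcyclohex-2-en-1-yl]ethyl}-3,4-dihydro-2H-pyran | CC(C)[Si](C(C)C)(C(C)C)OCC[C@@]1(CO[Si](C(C)C)(C(C)C)C(C)C)CCC=C(CC[C@@H]2C(C)=CCCC2(C)C)O1
F0 | step 16 | none | none
F2 | step 19 | (E)-2-[(4R)-2-methoxy-2-methyl-4-{(3E)-4-methyl-6-[(1S)-2,6,6-trimethylcyclohex-2-en-1-yl]hex-3-en-1-yl}-1,3-dioxolan-4-yl]ethenyl acetate | COC1(C)OC[C@](/C=C/OC(C)=O)(CC/C=C(\C)CC[C@@H]2C(C)=CCCC2(C)C)O1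
F3 | step 19 | (1E,3R,6E)-3-(acetyloxy)-3-(hydroxymethyl)-7-methyl-9-[(1S)-2,6,6-trimethylcyclohex-2-en-1-yl]nona-1,6-dien-1-yl acetate | CC(=O)O/C=C/[C@@](CO)(CC/C=C(\C)CC[C@@H]1C(C)=CCCC1(C)C)OC(C)=O
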